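**Assumption:** the SMILES is read as (4R,5S)-5-[(E)-heptadec-14-en-1-yl]-4,5-dihydroxycyclohex-2-en-1-one (cis-diol). Ring numbering C1 (C=O) to C6 (CH2) is also used for the matching carbons of open-chain intermediates. Compounds 1, 3, 6, 9 and 13 are bought.

## Retrosynthetic overview

1. 17 ⇒ 16: the only ring is closed last, by ring-closing metathesis across C2=C3.
2. 16 ⇒ 12 + 13: the C1–C6 bond comes from 1-lithio-1-methoxyallene, an acryloyl anion equivalent, opening the epoxide CH2 of 12; both carbons are electrophilic in normal reactivity.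
3. 12 ⇒ rac-11: a Sharpless kinetic resolution/epoxidation sets C4 and C5 together.
4. 11 ⇒ 2-lithioalkene 10 + acrolein; bromide 8 ⇒ 2,3-dibromopropene + C16 Grignard 7; bromide 5 ⇒ (E)-hex-3-enyl Grignard 4 + 1,10-dibromodecane.

## Route

Step 1
Reactants: 1 (E)-hex-3-en-1-ol
Product: 2 (E)-1-bromohex-3-ene
Conditions: CBr4, PPh3, CH2Cl2, 0 °C to rt
Reagents that add atoms: carbon tetrabromide, BrC(Br)(Br)Br
Why: Appel reaction; SN2 displacement on the alkoxyphosphonium gives the primary bromide without touching the (E)-alkene.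

Step 2
Reactants: 2 (E)-1-bromohex-3-ene; 3 1,10-dibromodecane (3 equiv)
Product: 5 (E)-16-bromohexadec-3-ene, via (E)-hex-3-en-1-ylmagnesium bromide 4 (not isolated)
Conditions: Mg, THF, 35 °C; then added to 3 and Li2CuCl4 (3 mol%), THF, −10 to 0 °C
Reagents that add atoms: none
Why: Kochi-type Li2CuCl4-catalysed sp3–sp3 Grignard cross-coupling; excess dibromide favours mono-coupling and the homoallylic Grignard keeps its (E)-geometry.

Step 3
Reactants: 5 (E)-16-bromohexadec-3-ene; 6 2,3-dibromoprop-1-ene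
Product: 8 (E)-2-bromononadeca-1,16-diene, via (E)-hexadec-13-en-1-ylmagnesium bromide 7 (not isolated)
Conditions: Mg, THF, 45 °C; then 6, THF, 0 °C to rt
Reagents that add atoms: none
Why: Grignard allylation of the allylic bromide (SN2 and SN2' give the same product); the vinylic C–Br bond is inert and is kept for the next step.

Step 4
Reactants: 8 (E)-2-bromononadeca-1,16-diene; 9 acrolein
Product: 11 rac-(E)-4-methylidenehenicosa-1,18-dien-3-ol, via (E)-nonadeca-1,16-dien-2-yllithium 10 (not isolated)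
Conditions: t-BuLi (2.1 equiv), Et2O, −78 °C; then 9, −78 °C; H2O
Reagents that add atoms: none
Why: Bromine–lithium exchange, then 1,2-addition of the alkenyllithium to acrolein, gives the racemic bis-allylic alcohol (C4 not yet controlled).

Step 5
Reactants: 11 rac-(E)-4-methylidenehenicosa-1,18-dien-3-ol
Product: 12 (1R)-1-[(2S)-2-[(E)-heptadec-14-en-1-yl]oxiran-2-yl]prop-2-en-1-ol
Conditions: Ti(OiPr)4 (15 mol%), D-(−)-diisopropyl tartrate (18 mol%), t-BuOOH (0.55 equiv), 4 Å molecular sieves, CH2Cl2, −20 °C, to about 52% conversion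
Reagents that add atoms: tert-butyl hydroperoxide, CC(C)(C)OO
Why: Sharpless asymmetric epoxidation run as a kinetic resolution; with the D-(−)-tartrate the (R)-alcohol reacts fast at its electron-richer 1,1-disubstituted alkene on the catalyst-chosen face to give the erythro epoxy alcohol, fixing C5 (S) and C4 (R) together, while (S)-11 is left behind and the remote chain alkene, not being allylic to the hydroxyl, is untouched.

Step 6
Reactants: 12 (1R)-1-[(2S)-2-[(E)-heptadec-14-en-1-yl]oxiran-2-yl]prop-2-en-1-ol; 13 methoxyallene (3 equiv)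
Product: 16 (5S,6R)-5-[(E)-heptadec-14-en-1-yl]-5,6-dihydroxyocta-1,7-dien-3-one, via 1-lithio-1-methoxyallene 14 (not isolated), via allenyl ether diol 15 (not isolated)
Conditions: 13, n-BuLi, THF, −40 °C; 12 (pre-treated with n-BuLi, 1.0 equiv, THF, −78 °C) added, −40 to 0 °C; H2O, concentrate; then 0.5 M aq. oxalic acid, THF, 0 °C
Reagents that add atoms: water, O
Why: Acyl anion (acryloyl d1) alkylation: the α-lithiated alkoxyallene opens the epoxide by SN2 at the unhindered CH2 (C6), so the tertiary C5–O stereocentre is retained, and mild acid hydrolysis of the 1-alkoxyallene unmasks the vinyl ketone.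

Step 7
Reactants: 16 (5S,6R)-5-[(E)-heptadec-14-en-1-yl]-5,6-dihydroxyocta-1,7-dien-3-one
Product: 17 (4R,5S)-5-[(E)-heptadec-14-en-1-yl]-4,5-dihydroxycyclohex-2-en-1-one
Conditions: second-generation Grubbs catalyst RuCl2(=CHPh)(PCy3)(H2IMes) (3 mol%), CH2Cl2 (2 mM), 40 °C, 1 h; ethyl vinyl ether quench
Reagents that add atoms: none
Why: Ring-closing metathesis of the two terminal vinyl groups closes the six-membered enone with loss of ethene faster than the catalyst engages the remote internal (E)-alkene; no stereocentre is touched, so the erythro diol becomes the cis-4,5-diol.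

## Compound list

1 | (E)-hex-3-en-1-ol | CC/C=C/CCO | starting material
2 | (E)-1-bromohex-3-ene | CC/C=C/CCBr | intermediate
3 | 1,10-dibromodecane | BrCCCCCCCCCCBr | starting material
4 | (E)-hex-3-en-1-ylmagnesium bromide | CC/C=C/CC[Mg]Br | intermediate
5 | (E)-16-bromohexadec-3-ene | CC/C=C/CCCCCCCCCCCCBr | intermediate
6 | 2,3-dibromoprop-1-ene | C=C(Br)CBr | starting material
7 | (E)-hexadec-13-en-1-ylmagnesium bromide | CC/C=C/CCCCCCCCCCCC[Mg]Br | intermediate
8 | (E)-2-bromononadeca-1,16-diene | C=C(Br)CCCCCCCCCCCCC/C=C/CC | intermediate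
9 | acrolein | C=CC=O | starting material
10 | (E)-nonadeca-1,16-dien-2-yllithium | [Li]C(=C)CCCCCCCCCCCCC/C=C/CC | intermediate
11 | rac-(E)-4-methylidenehenicosa-1,18-dien-3-ol | C=CC(O)C(=C)CCCCCCCCCCCCC/C=C/CC | intermediate
12 | (1R)-1-[(2S)-2-[(E)-heptadec-14-en-1-yl]oxiran-2-yl]prop-2-en-1-ol | CC/C=C/CCCCCCCCCCCCC[C@]1(CO1)[C@H](O)C=C | intermediate
13 | methoxyallene (1-methoxypropa-1,2-diene) | COC=C=C | starting material
14 | 1-lithio-1-methoxyallene | COC([Li])=C=C | intermediate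
15 | (3R,4S)-4-[(E)-heptadec-14-en-1-yl]-6-methoxyocta-1,6,7-triene-3,4-diol (dilithium alkoxide until the quench) | C=C=C(OC)C[C@@](O)(CCCCCCCCCCCCC/C=C/CC)[C@H](O)C=C | intermediate
16 | (5S,6R)-5-[(E)-heptadec-14-en-1-yl]-5,6-dihydroxyocta-1,7-dien-3-one | C=CC(=O)C[C@@](O)(CCCCCCCCCCCCC/C=C/CC)[C@H](O)C=C | intermediate
17 | (4R,5S)-5-[(E)-heptadec-14-en-1-yl]-4,5-dihydroxycyclohex-2-en-1-one | CC/C=C/CCCCCCCCCCCCC[C@]1(O)CC(=O)C=C[C@H]1O | target

## Step count and risks

Total steps: 7. Longest linear sequence: 7 (1 → 17).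

**Step 6** is the most likely to fail. The lithiated allene must open a 2,2-disubstituted epoxide that carries a neighbouring lithium alkoxide. The product is a β-hydroxy vinyl ketone that can dehydrate, close to a tetrahydropyranone by oxa-Michael addition, or sit as a five-ring hemiketal. The fallback sets out from 12 and comes back at 16, replacing the acryloyl anion by a formyl anion and building the enone afterwards:
- The lithium alkoxide of 12 is opened with 2-lithio-1,3-dithiane (n-BuLi, THF/DMPU, −20 °C to rt) to give (3R,4S,18E)-4-(1,3-dithian-2-ylmethyl)henicosa-1,18-diene-3,4-diol F1.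
- 2,2-Dimethoxypropane and PPTS give the acetonide 2-{[(4S,5R)-5-ethenyl-4-[(E)-heptadec-14-en-1-yl]-2,2-dimethyl-1,3-dioxolan-4-yl]methyl}-1,3-dithiane F2.
- Methyl iodide and CaCO3 in aqueous MeCN free 2-[(4S,5R)-5-ethenyl-4-[(E)-heptadec-14-en-1-yl]-2,2-dimethyl-1,3-dioxolan-4-yl]acetaldehyde F3.
- Vinylmagnesium bromide (THF, −78 °C) gives 1-[(4S,5R)-5-ethenyl-4-[(E)-heptadec-14-en-1-yl]-2,2-dimethyl-1,3-dioxolan-4-yl]but-3-en-2-ol F4 as both carbinol epimers.
- Dess–Martin periodinane gives 1-[(4S,5R)-5-ethenyl-4-[(E)-heptadec-14-en-1-yl]-2,2-dimethyl-1,3-dioxolan-4-yl]but-3-en-2-one F5.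
- 80% aqueous acetic acid at rt removes the acetonide and returns 16.

**Step 5** is next. The yield cannot exceed 50%, the two allylic alkenes of 11 must be told apart, and the tertiary epoxide can be opened by the titanium alkoxide medium. The fallback sets out from 11 and comes back at 12, separating the resolution from the epoxidation:
- Novozym 435 (immobilised Candida antarctica lipase B) with vinyl acetate in hexane at 30 °C acylates the (R)-alcohol to (3R,18E)-4-methylidenehenicosa-1,18-dien-3-yl acetate F6, which is separated from unreacted (S)-11.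
- K2CO3 in MeOH gives (3R,18E)-4-methylidenehenicosa-1,18-dien-3-ol F7.
- VO(acac)2 (2 mol%) and t-BuOOH in CH2Cl2 at 0 °C then give 12. This hydroxyl-directed epoxidation takes the more substituted alkene and is erythro-selective for 2-substituted allylic alcohols because of allylic 1,2-strain.

**Step 7** is third. The ruthenium carbene may also engage the chain alkene (E/Z erosion or truncation), and the vinyl ketone is prone to oligomerise. The fallback sets out from 16 and comes back at 17, closing the ring at the alcohol oxidation level with a catalyst that ignores internal alkenes: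
- NaBH4 and CeCl3·7H2O in MeOH at −78 °C (Luche reduction) give (3RS,5S,6R)-5-[(E)-heptadec-14-en-1-yl]octa-1,7-diene-3,5,6-triol F8.
- First-generation Grubbs catalyst RuCl2(=CHPh)(PCy3)2 (5 mol%, CH2Cl2, 40 °C) closes (1S,2R,5RS)-1-[(E)-heptadec-14-en-1-yl]cyclohex-3-ene-1,2,5-triol F9.
- PhB(OH)2 and MgSO4 in CH2Cl2 mask the cis-1,2-diol as the cyclic phenylboronate of that triol F10.
- MnO2 in CH2Cl2 oxidises the remaining allylic alcohol to the 4,5-O-phenylboronate of the target enone F11.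
- Exchange with pinacol in THF at rt releases 17 under neutral conditions.

## Further compounds

F1 | step 6 | (3R,4S,18E)-4-(1,3-dithian-2-ylmethyl)henicosa-1,18-diene-3,4-diol | S1CCCSC1C[C@@](O)(CCCCCCCCCCCCC/C=C/CC)[C@H](O)C=C
F2 | step 6 | 2-{[(4S,5R)-5-ethenyl-4-[(E)-heptadec-14-en-1-yl]-2,2-dimethyl-1,3-dioxolan-4-yl]methyl}-1,3-dithiane | S1CCCSC1C[C@]2(CCCCCCCCCCCCC/C=C/CC)OC(C)(C)O[C@@H]2C=C
F3 | step 6 | 2-[(4S,5R)-5-ethenyl-4-[(E)-heptadec-14-en-1-yl]-2,2-dimethyl-1,3-dioxolan-4-yl]acetaldehyde | O=CC[C@]1(CCCCCCCCCCCCC/C=C/CC)OC(C)(C)O[C@@H]1C=C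
F4 | step 6 | 1-[(4S,5R)-5-ethenyl-4-[(E)-heptadec-14-en-1-yl]-2,2-dimethyl-1,3-dioxolan-4-yl]but-3-en-2-ol (both carbinol epimers) | C=CC(O)C[C@]1(CCCCCCCCCCCCC/C=C/CC)OC(C)(C)O[C@@H]1C=C
F5 | step 6 | 1-[(4S,5R)-5-ethenyl-4-[(E)-heptadec-14-en-1-yl]-2,2-dimethyl-1,3-dioxolan-4-yl]but-3-en-2-one | C=CC(=O)C[C@]1(CCCCCCCCCCCCC/C=C/CC)OC(C)(C)O[C@@H]1C=C
F6 | step 5 | (3R,18E)-4-methylidenehenicosa-1,18-dien-3-yl acetate | CC/C=C/CCCCCCCCCCCCCC(=C)[C@H](OC(C)=O)C=C
F7 | step 5 | (3R,18E)-4-methylidenehenicosa-1,18-dien-3-ol | CC/C=C/CCCCCCCCCCCCCC(=C)[C@H](O)C=C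
F8 | step 7 | (3RS,5S,6R)-5-[(E)-heptadec-14-en-1-yl]octa-1,7-diene-3,5,6-triol | C=CC(O)C[C@@](O)(CCCCCCCCCCCCC/C=C/CC)[C@H](O)C=C
F9 | step 7 | (1S,2R,5RS)-1-[(E)-heptadec-14-en-1-yl]cyclohex-3-ene-1,2,5-triol | CC/C=C/CCCCCCCCCCCCC[C@]1(O)CC(O)C=C[C@H]1O
F10 | step 7 | cyclic phenylboronate of the cyclohexenetriol across its cis-1,2-diol (fused 2-phenyl-1,3,2-dioxaborolane, allylic C5–OH free) | CC/C=C/CCCCCCCCCCCCC[C@]12CC(O)C=C[C@H]1OB(c3ccccc3)O2
F11 | step 7 | 4,5-O-phenylboronate of (4R,5S)-5-[(E)-heptadec-14-en-1-yl]-4,5-dihydroxycyclohex-2-en-1-one | CC/C=C/CCCCCCCCCCCCC[C@]12CC(=O)C=C[C@H]1OB(c3ccccc3)O2
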